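**Retrosynthetic overview**
- The C8 methyl carbinol comes from β-face methyl addition to a C8 ketone; the acid and the C3 ketone are unmasked last.
- The C11–C12 bond joins a zinc homoenolate of the C8 ketone (from ring opening of a C8/C9/C11 cyclopropanol) to the allylic chloride of an (E,E,E)-ω-carboxylated farnesyl unit, itself made from farnesyl acetate by terminal allylic oxidation.
- The cyclopropanol comes from β-face cyclopropanation of the C8 silyl enol ether formed by conjugate methylation of a bicyclic enone, which sets the C10 quaternary centre and the cis ring fusion.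
- The enone comes from Birch reduction of 6-methoxy-1,1-dimethyl-2-tetralone ketal, followed by enantioselective β,γ→α,β olefin isomerisation, which sets C5.
- Ring order: ring A (C3 oxygen, C4 gem-dimethyl) is carbocyclic from the start; ring B is unveiled from the anisole ring; the only ring made later is the transient cyclopropane.

Assumption: the SMILES is read literally as (5S,8R,9R,10S), i.e. C5–H and the C10 methyl are cis (cis-fused decalin), C8 carries α-OH/β-CH3 and C9 the β side chain; polypodane numbering is used (ring A = C1–C5, C10 with C3 the carbonyl and C4 the CMe2 carbon; ring B = C5–C10; side chain from C11) and β is the face of the C10 methyl.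

**Step 1**
Reactants: 1 6-methoxy-2-tetralone
Product: 2 6-methoxy-1,1-dimethyl-3,4-dihydronaphthalen-2(1H)-one
Conditions: KOtBu (2.2 equiv), MeI (2.5 equiv), THF, 0 °C → rt
Reagents that add atoms: iodomethane, CI
Why: Enolate alkylation: the benzylic α-carbon of the β-tetralone is deprotonated far more readily than C3 and is methylated twice, placing the gem-dimethyl group (future C4) next to the aromatic ring; no stereocentre is formed.

**Step 2**
Reactants: 2 6-methoxy-1,1-dimethyl-3,4-dihydronaphthalen-2(1H)-one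
Product: 3 6'-methoxy-1',1'-dimethyl-3',4'-dihydro-1'H-spiro[1,3-dioxolane-2,2'-naphthalene]
Conditions: HOCH2CH2OH, p-TsOH (cat.), toluene, reflux (Dean–Stark)
Reagents that add atoms: ethane-1,2-diol, OCCO
Why: Acid-catalysed ketalisation masks the future C3 ketone, which has to survive a dissolving-metal reduction and two organometallic steps.

**Step 3**
Reactants: 3 6'-methoxy-1',1'-dimethyl-3',4'-dihydro-1'H-spiro[1,3-dioxolane-2,2'-naphthalene]
Product: 5 5',5'-dimethyl-1',3',4',5',7',8'-hexahydro-2'H-spiro[1,3-dioxolane-2,6'-naphthalen]-2'-one (C8 ketone; C5=C10 olefin), via dihydroanisole 4 (not isolated)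
Conditions: Li, NH3(l), t-BuOH, THF, −78 → −33 °C; H2O quench; then (CO2H)2, MeOH/H2O/THF, rt
Reagents that add atoms: water, O
Why: Birch reduction of the anisole keeps the tetrasubstituted ring-fusion olefin and the enol ether; oxalic acid then hydrolyses only the enol ether, giving the unconjugated β,γ-enone without moving the double bond or opening the dioxolane.

**Step 4**
Reactants: 5 5',5'-dimethyl-1',3',4',5',7',8'-hexahydro-2'H-spiro[1,3-dioxolane-2,6'-naphthalen]-2'-one
Product: 6 (4a'S)-5',5'-dimethyl-3',4',4a',5',7',8'-hexahydro-2'H-spiro[1,3-dioxolane-2,6'-naphthalen]-2'-one (conjugated enone C8(=O)–C9=C10; 5S)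
Conditions: 9-amino-9-deoxy-epi-quinine (10 mol %), Cl3CCO2H (20 mol %), toluene, rt
Reagents that add atoms: none
Why: Primary-amine (dienamine) catalysed enantioselective olefin isomerisation, a known reaction type for Birch-derived β,γ-cyclohexenones: the protonated quinuclidine of the catalyst delivers the proton to one face of the γ-carbon C5, creating the 5S centre (the quinidine-derived pseudo-enantiomer is used instead if it proves to be the one that gives 5S).

**Step 5**
Reactants: 6 (4a'S)-conjugated enone ketal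
Product: 7 (5S,10S)-C8 trimethylsilyl enol ether (C8=C9) of cis-fused 4,4,10-trimethyldecalin-3,8-dione 3-ethylene ketal
Conditions: Me2CuLi (from MeLi and CuI, 1.5 equiv), TMSCl (3 equiv), Et2O/THF, −78 → −30 °C; Et3N
Reagents that add atoms: methyllithium, [Li]C; chlorotrimethylsilane, C[Si](C)(C)Cl
Why: Cuprate conjugate addition to a Δ1(9)-octal-2-one-type enone, which is known to give the cis ring fusion: methyl enters C10 on the face of C5–H (the other face would be syn-diaxial to the axial C4 methyl), setting 10S, and TMSCl traps the enolate regiospecifically as the C8=C9 silyl enol ether.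

**Step 6**
Reactants: 7 (5S,10S)-C8 trimethylsilyl enol ether
Product: 9 (5S,8S,9R,10S)-8β,9β-methano-8α-hydroxy-4,4,10-trimethyl-cis-decalin-3-one ethylene ketal (tertiary cyclopropanol; cyclopropane CH2 = C11), via siloxycyclopropane 8 (not isolated)
Conditions: Et2Zn, CH2I2, CH2Cl2, 0 °C → rt; then K2CO3 (cat.), MeOH, 0 °C
Reagents that add atoms: diiodomethane, ICI
Why: Furukawa–Simmons–Smith cyclopropanation of the electron-rich enol ether from the convex β-face of the cis-decalin (the α-face is screened by the axial C1 of ring A) fixes C9 (C11 β, H α) and C8–O α in one stereospecific syn addition; mild methanolysis then frees the cyclopropanol.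

**Step 7**
Reactants: 10 (2E,6E)-farnesyl acetate
Product: 11 (2E,6E,10E)-12-hydroxy-3,7,11-trimethyldodeca-2,6,10-trien-1-yl acetate
Conditions: SeO2 (cat.), salicylic acid (cat.), t-BuOOH, CH2Cl2, rt
Reagents that add atoms: tert-butyl hydroperoxide, CC(C)(C)OO
Why: Catalytic SeO2 allylic oxidation (ene reaction then [2,3]-sigmatropic shift) attacks the (E)-methyl of the terminal, most electron-rich trisubstituted olefin, giving the E allylic alcohol; the 2,3-olefin is deactivated by the acetate.

**Step 8**
Reactants: 11 (2E,6E,10E)-12-hydroxy-3,7,11-trimethyldodeca-2,6,10-trien-1-yl acetate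
Product: 13 (2E,6E,10E)-12-acetoxy-2,6,10-trimethyldodeca-2,6,10-trienoic acid, via enal 12 (not isolated)
Conditions: TEMPO (cat.), PhI(OAc)2, CH2Cl2, rt; then NaClO2, NaH2PO4, 2-methyl-2-butene, t-BuOH/H2O, 0 °C → rt
Reagents that add atoms: sodium chlorite, [Na+].[O-]Cl=O
Why: Oxoammonium oxidation of the allylic alcohol to the E-enal followed in the same flask by Pinnick oxidation; both are mild enough to leave the acetate and the olefin geometries untouched (any enal already formed in step 7 converges here).

**Step 9**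
Reactants: 13 (2E,6E,10E)-12-acetoxy-2,6,10-trimethyldodeca-2,6,10-trienoic acid
Product: 15 methyl (2E,6E,10E)-12-hydroxy-2,6,10-trimethyldodeca-2,6,10-trienoate, via potassium carboxylate 14 (not isolated)
Conditions: K2CO3, MeOH, rt; evaporate; then MeI, DMF, rt
Reagents that add atoms: iodomethane, CI
Why: Carbonate-mediated methanolysis removes the acetate while the acid sits as its carboxylate, which is then O-methylated by SN2 alkylation; the free allylic alcohol is not alkylated by K2CO3/MeI.

**Step 10**
Reactants: 15 methyl (2E,6E,10E)-12-hydroxy-2,6,10-trimethyldodeca-2,6,10-trienoate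
Product: 16 methyl (2E,6E,10E)-12-chloro-2,6,10-trimethyldodeca-2,6,10-trienoate
Conditions: NCS, Me2S, CH2Cl2, −30 → 0 °C
Reagents that add atoms: N-chlorosuccinimide, ClN1C(=O)CCC1=O
Why: Corey–Kim chlorination: chloride displaces the alkoxysulfonium group by SN2 without allylic transposition, so the E geometry is kept.

**Step 11**
Reactants: 9 (5S,8S,9R,10S)-cyclopropanol; 16 methyl (2E,6E,10E)-12-chloro-2,6,10-trimethyldodeca-2,6,10-trienoate
Product: 18 methyl (2E,6E,10E)-13-[(5S,9R,10S)-3,3-ethylenedioxy-4,4,10-trimethyl-8-oxo-cis-decalin-9β-yl]-2,6,10-trimethyltrideca-2,6,10-trienoate, via zinc homoenolate 17 (not isolated)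
Conditions: Et2Zn (0.55 equiv), THF/DMA, 0 °C → rt; then 16 (1.1 equiv), NiCl2·glyme (10 mol %), 2,6-bis(4,5-dihydrooxazol-2-yl)pyridine (13 mol %), DMA, 0 °C → rt
Reagents that add atoms: none
Why: Proposed new method: Et2Zn deprotonates the cyclopropanol and the zinc cyclopropoxide opens by strain-driven cleavage of the C8–C11 bond to the carbonyl-chelated primary β-zincio ketone (homoenolate; C9 and its configuration untouched), which transmetalates to nickel and couples with the allylnickel species from 16 at its unhindered primary terminus, so the normally electrophilic β-carbon of the C8 ketone (C11) is joined to the electrophilic allylic carbon (C12) with the linear E olefin retained; the closest known reactions are copper- and palladium-catalysed couplings of zinc homoenolates made from cyclopropanols or siloxycyclopropanes and nickel/pybox-catalysed Negishi couplings of alkylzinc reagents with allylic chlorides (copper is avoided because it would give SN2' attack at the trisubstituted terminus).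

**Step 12**
Reactants: 18 keto ester ketal
Product: 19 methyl (2E,6E,10E)-13-[(5S,8R,9R,10S)-3,3-ethylenedioxy-8α-hydroxy-4,4,8β,10-tetramethyl-cis-decalin-9β-yl]-2,6,10-trimethyltrideca-2,6,10-trienoate
Conditions: MeMgBr (2 equiv), LaCl3·2LiCl (1 equiv), THF, −78 → −40 °C; then H2O/NH4Cl
Reagents that add atoms: methylmagnesium bromide, C[Mg]Br
Why: Lewis-acid-promoted Grignard 1,2-addition: the cis-decalin prefers the chair–chair form with C1 axial on ring B (the other form would push the 4α-methyl into ring B), so methyl enters C8 by equatorial attack from the convex β-face and gives 8β-CH3/8α-OH (8R); LaCl3·2LiCl suppresses enolisation toward the epimerisable C9 and the hindered conjugated ester is inert at −78 °C.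

**Step 13**
Reactants: 19 hydroxy ester ketal
Product: 21 myrrhanone B, via lithium carboxylate 20 (not isolated)
Conditions: LiOH, THF/MeOH/H2O, 45 °C; then 2 M HCl to pH 1, THF, rt
Reagents that add atoms: lithium hydroxide, [Li+].[OH-]; water, O
Why: Saponification of the methyl ester followed by acid-catalysed hydrolysis of the hindered dioxolane on acidification; dilute acid at rt leaves the tertiary alcohol and the trisubstituted olefins untouched, and no stereocentre is affected.

**Compound list**
1 | 6-methoxy-3,4-dihydronaphthalen-2(1H)-one (6-methoxy-2-tetralone) | COc1ccc2c(c1)CCC(=O)C2 | starting material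
2 | 6-methoxy-1,1-dimethyl-3,4-dihydronaphthalen-2(1H)-one | COc1ccc2c(c1)CCC(=O)C2(C)C | intermediate
3 | 6'-methoxy-1',1'-dimethyl-3',4'-dihydro-1'H-spiro[1,3-dioxolane-2,2'-naphthalene] | COc1ccc2c(c1)CCC1(OCCO1)C2(C)C | intermediate
4 | 6'-methoxy-1',1'-dimethyl-3',4',5',8'-tetrahydro-1'H-spiro[1,3-dioxolane-2,2'-naphthalene] (dihydroanisole enol ether) | COC1=CCC2=C(C1)CCC1(OCCO1)C2(C)C | intermediate (not isolated)
5 | 5',5'-dimethyl-1',3',4',5',7',8'-hexahydro-2'H-spiro[1,3-dioxolane-2,6'-naphthalen]-2'-one (β,γ-enone) | O=C1CCC2=C(C1)CCC1(OCCO1)C2(C)C | intermediate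
6 | (4a'S)-5',5'-dimethyl-3',4',4a',5',7',8'-hexahydro-2'H-spiro[1,3-dioxolane-2,6'-naphthalen]-2'-one (conjugated enone, 5S) | O=C1C=C2CCC3(OCCO3)C(C)(C)[C@H]2CC1 | intermediate
7 | (5S,10S)-C8 trimethylsilyl enol ether (C8=C9) of cis-fused 4,4,10-trimethyldecalin-3,8-dione 3-ethylene ketal | C[Si](C)(C)OC1=C[C@@]2(C)CCC3(OCCO3)C(C)(C)[C@H]2CC1 | intermediate
8 | (5S,8S,9R,10S)-8β,9β-methano-8α-(trimethylsilyloxy)-4,4,10-trimethyl-cis-decalin-3-one ethylene ketal | C1[C@@H]2[C@@]3(C)CCC4(OCCO4)C(C)(C)[C@H]3CC[C@@]21O[Si](C)(C)C | intermediate (not isolated)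
9 | (5S,8S,9R,10S)-8β,9β-methano-8α-hydroxy-4,4,10-trimethyl-cis-decalin-3-one ethylene ketal (cyclopropanol) | C1[C@@H]2[C@@]3(C)CCC4(OCCO4)C(C)(C)[C@H]3CC[C@@]21O | intermediate
10 | (2E,6E)-3,7,11-trimethyldodeca-2,6,10-trien-1-yl acetate ((E,E)-farnesyl acetate) | CC(C)=CCC/C(C)=C/CC/C(C)=C/COC(C)=O | starting material
11 | (2E,6E,10E)-12-hydroxy-3,7,11-trimethyldodeca-2,6,10-trien-1-yl acetate | OC/C(C)=C/CC/C(C)=C/CC/C(C)=C/COC(C)=O | intermediate
12 | (2E,6E,10E)-3,7,11-trimethyl-12-oxododeca-2,6,10-trien-1-yl acetate (enal) | O=C/C(C)=C/CC/C(C)=C/CC/C(C)=C/COC(C)=O | intermediate (not isolated)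
13 | (2E,6E,10E)-12-acetoxy-2,6,10-trimethyldodeca-2,6,10-trienoic acid | OC(=O)/C(C)=C/CC/C(C)=C/CC/C(C)=C/COC(C)=O | intermediate
14 | potassium (2E,6E,10E)-12-hydroxy-2,6,10-trimethyldodeca-2,6,10-trienoate | [K+].[O-]C(=O)/C(C)=C/CC/C(C)=C/CC/C(C)=C/CO | intermediate (not isolated)
15 | methyl (2E,6E,10E)-12-hydroxy-2,6,10-trimethyldodeca-2,6,10-trienoate | COC(=O)/C(C)=C/CC/C(C)=C/CC/C(C)=C/CO | intermediate
16 | methyl (2E,6E,10E)-12-chloro-2,6,10-trimethyldodeca-2,6,10-trienoate | COC(=O)/C(C)=C/CC/C(C)=C/CC/C(C)=C/CCl | intermediate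
17 | bis{[(5S,9R,10S)-3,3-ethylenedioxy-4,4,10-trimethyl-8-oxo-cis-decalin-9β-yl]methyl}zinc (zinc homoenolate) | [Zn](C[C@@H]1[C@@]2(C)CCC3(OCCO3)C(C)(C)[C@H]2CCC1=O)C[C@@H]1[C@@]2(C)CCC3(OCCO3)C(C)(C)[C@H]2CCC1=O | intermediate (not isolated)
18 | methyl (2E,6E,10E)-13-[(5S,9R,10S)-3,3-ethylenedioxy-4,4,10-trimethyl-8-oxo-cis-decalin-9β-yl]-2,6,10-trimethyltrideca-2,6,10-trienoate | COC(=O)/C(C)=C/CC/C(C)=C/CC/C(C)=C/CC[C@@H]1[C@@]2(C)CCC3(OCCO3)C(C)(C)[C@H]2CCC1=O | intermediate
19 | methyl (2E,6E,10E)-13-[(5S,8R,9R,10S)-3,3-ethylenedioxy-8α-hydroxy-4,4,8β,10-tetramethyl-cis-decalin-9β-yl]-2,6,10-trimethyltrideca-2,6,10-trienoate | COC(=O)/C(C)=C/CC/C(C)=C/CC/C(C)=C/CC[C@@H]1[C@@]2(C)CCC3(OCCO3)C(C)(C)[C@H]2CC[C@@]1(C)O | intermediate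
20 | lithium (2E,6E,10E)-13-[(5S,8R,9R,10S)-3,3-ethylenedioxy-8α-hydroxy-4,4,8β,10-tetramethyl-cis-decalin-9β-yl]-2,6,10-trimethyltrideca-2,6,10-trienoate | [Li+].[O-]C(=O)/C(C)=C/CC/C(C)=C/CC/C(C)=C/CC[C@@H]1[C@@]2(C)CCC3(OCCO3)C(C)(C)[C@H]2CC[C@@]1(C)O | intermediate (not isolated)
21 | myrrhanone B, (2E,6E,10E)-13-[(1R,2R,4aS,8aS)-2-hydroxy-2,5,5,8a-tetramethyl-6-oxodecahydronaphthalen-1-yl]-2,6,10-trimethyltrideca-2,6,10-trienoic acid | C/C(=C\CC/C(C)=C/CC[C@@H]1[C@@]2(C)CCC(=O)C(C)(C)[C@H]2CC[C@@]1(C)O)CC/C=C(\C)C(=O)O | target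

**Step count**
Total: 13 steps. Longest linear sequence: 9 steps (steps 1–6, 11, 12, 13 from 6-methoxy-2-tetralone); the side-chain branch is steps 7–10.

**Steps most likely to fail, with fallbacks**

Step 4 (enantioselective isomerisation; the γ-carbon is flanked by the C4 quaternary centre, so rate and ee are uncertain). The fallback sets out from 5 and comes back at 6. NaOMe in MeOH at rt equilibrates 5 to the racemic conjugated enone F1, which is resolved by preparative SFC on an amylose tris(3,5-dimethylphenylcarbamate) phase to give 6. The unwanted enantiomer is returned to achiral 5 by kinetic deconjugation (LDA, THF, −78 °C; AcOH quench) and recycled. This replaces asymmetric catalysis by resolution with recycling.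

Step 11 (homoenolate–allyl coupling; possible ring-opening to the 9-methyl ketone, β-hydride loss to the α-methylene ketone, or allyl homocoupling). The fallback sets out from 9 (16 is used unchanged) and comes back at 18. N-Iodosuccinimide in CH2Cl2 at 0 °C opens the cyclopropanol electrophilically at the C8–C11 bond to the β-iodo ketone F2, with C9 untouched. F2 and 16 are then joined by nickel-catalysed reductive cross-electrophile coupling (NiCl2·glyme, 4,4'-di-tert-butyl-2,2'-bipyridine, Zn powder, MgCl2, DMA, rt), a known reaction type for alkyl halides with allylic electrophiles that gives linear E products. No preformed organozinc is needed.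

Step 12 (facial selectivity of methyl addition; if the other chair–chair form reacts, the 8-epimer results). The fallback sets out from 18 and comes back at 19. Non-basic Lombardo methylenation (Zn, CH2Br2, TiCl4, THF/CH2Cl2, 0 °C) gives the exocyclic 8-methylene compound F3. Oxymercuration with Hg(OAc)2 (1.0 equiv, THF/H2O, 0 °C) gives the hydroxy organomercurial F4, and NaBH4/NaOH demercuration gives 19. Here oxygen, not carbon, is the group delivered to C8 from the more accessible face, so the outcome is opposite to that of direct Grignard addition; 1,1-disubstituted olefins are oxymercurated well ahead of the trisubstituted ones in the side chain.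

**Further compounds**
F1 | step 4 | racemic 5',5'-dimethyl-3',4',4a',5',7',8'-hexahydro-2'H-spiro[1,3-dioxolane-2,6'-naphthalen]-2'-one | O=C1C=C2CCC3(OCCO3)C(C)(C)C2CC1
F2 | step 11 | (5S,9R,10S)-3,3-ethylenedioxy-9β-(iodomethyl)-4,4,10-trimethyl-cis-decalin-8-one | IC[C@@H]1[C@@]2(C)CCC3(OCCO3)C(C)(C)[C@H]2CCC1=O
F3 | step 12 | methyl (2E,6E,10E)-13-[(5S,9S,10R)-3,3-ethylenedioxy-4,4,10-trimethyl-8-methylidene-cis-decalin-9β-yl]-2,6,10-trimethyltrideca-2,6,10-trienoate | COC(=O)/C(C)=C/CC/C(C)=C/CC/C(C)=C/CC[C@@H]1[C@@]2(C)CCC3(OCCO3)C(C)(C)[C@H]2CCC1=C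
F4 | step 12 | methyl (2E,6E,10E)-13-[(5S,8R,9R,10S)-8β-(acetoxymercuriomethyl)-3,3-ethylenedioxy-8α-hydroxy-4,4,10-trimethyl-cis-decalin-9β-yl]-2,6,10-trimethyltrideca-2,6,10-trienoate | COC(=O)/C(C)=C/CC/C(C)=C/CC/C(C)=C/CC[C@@H]1[C@@]2(C)CCC3(OCCO3)C(C)(C)[C@H]2CC[C@@]1(C[Hg]OC(C)=O)O
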